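**Retrosynthetic overview**
1. Target ⇐ one hydrogenolysis of a macrocycle that carries two O-benzyl groups and two benzylic OH groups.
2. Macrocycle ⇐ intramolecular 2-pyrone/vinyl sulfone Diels–Alder, then loss of CO2 and of PhSO2H: ring B (the meta-linked benzene) and the 18-membered ring form in the same operation.
3. Open-chain precursor ⇐ Chan–Lam C–O coupling (ring C–O–ring D) of an arylboronate half with a phenol half.
4. Boronate half ⇐ benzylzinc addition to a 2-(pyron-3-yloxy)benzaldehyde (SNAr of 3-hydroxy-2-pyrone on a fluoroaldehyde from ortho-lithiation); phenol half ⇐ allylation and cross-metathesis of 4-(benzyloxy)-3-hydroxybenzaldehyde.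
5. Ring order: rings A, C and D are bought as arenes; ring B and the macrocycle are made last, together.

Ring labels: A = OMe/OH ring, B = meta-phenylene, C = OH ring carrying the second ether, D = para-phenylene.

Assumption: the target SMILES has no stereocentre and no stereogenic axis, so the compound is achiral and no stereocontrol is needed. The two carbinol centres carried from steps 4 and 5 are racemic (diastereomer mixtures from step 7 on) and are erased in step 9.

**Route**

Step 1
Reactants: 1 3-fluoro-4-methoxyphenol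
Product: 2 4-(benzyloxy)-2-fluoro-1-methoxybenzene
Conditions: BnBr, K2CO3, DMF, rt
Reagents that add atoms: benzyl bromide (BrCc1ccccc1)
Why: Williamson O-benzylation of the phenol; the benzyl ether survives every later step and falls off in the final hydrogenolysis.

Step 2
Reactants: 2 4-(benzyloxy)-2-fluoro-1-methoxybenzene
Product: 4 6-(benzyloxy)-2-fluoro-3-methoxybenzaldehyde, via aryllithium 3 (not isolated)
Conditions: n-BuLi, THF, −78 °C; DMF, −78 → 0 °C; 1 M HCl
Reagents that add atoms: N,N-dimethylformamide (CN(C)C=O)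
Why: Directed ortho-metalation at the only C–H flanked by F and OBn (the most acidic site), then DMF formylation; −78 °C prevents LiF loss to a benzyne.

Step 3
Reactants: 4 6-(benzyloxy)-2-fluoro-3-methoxybenzaldehyde; 5 3-hydroxy-2H-pyran-2-one
Product: 6 6-(benzyloxy)-3-methoxy-2-[(2-oxo-2H-pyran-3-yl)oxy]benzaldehyde
Conditions: Cs2CO3, dry DMSO, 80 °C
Reagents that add atoms: none
Why: SNAr (addition–elimination) in which the ortho-formyl group activates the C–F bond and the pyronolate oxygen is the nucleophile, giving the aryl pyronyl ether.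

Step 4
Reactants: 6 6-(benzyloxy)-3-methoxy-2-[(2-oxo-2H-pyran-3-yl)oxy]benzaldehyde; 7 2-[4-(bromomethyl)phenyl]-4,4,5,5-tetramethyl-1,3,2-dioxaborolane
Product: 9 rac-1-{6-(benzyloxy)-3-methoxy-2-[(2-oxo-2H-pyran-3-yl)oxy]phenyl}-2-[4-(4,4,5,5-tetramethyl-1,3,2-dioxaborolan-2-yl)phenyl]ethan-1-ol, via benzylzinc bromide 8 (not isolated)
Conditions: 7, Zn dust, LiCl, THF, 0 °C; then 6, MgCl2, THF, rt; aq NH4Cl
Reagents that add atoms: none
Why: Zinc insertion into the benzylic bromide and chemoselective 1,2-addition of the benzylzinc to the aldehyde (lactone and Bpin are tolerated); the new carbinol centre is racemic and is removed in step 9.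

Step 5
Reactants: 10 4-(benzyloxy)-3-hydroxybenzaldehyde
Product: 11 rac-1-[4-(benzyloxy)-3-hydroxyphenyl]but-3-en-1-ol
Conditions: allyl bromide, Zn dust, THF/sat. aq NH4Cl, rt
Reagents that add atoms: allyl bromide (C=CCBr)
Why: Zinc-mediated Barbier allylation in aqueous medium tolerates the free phenol; the carbinol centre is racemic and is removed in step 9.

Step 6
Reactants: 11 rac-1-[4-(benzyloxy)-3-hydroxyphenyl]but-3-en-1-ol
Product: 12 rac-(E)-1-[4-(benzyloxy)-3-hydroxyphenyl]-4-(phenylsulfonyl)but-3-en-1-ol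
Conditions: phenyl vinyl sulfone (2 equiv), Grubbs II (5 mol %), CH2Cl2, 40 °C
Reagents that add atoms: phenyl vinyl sulfone (C=CS(=O)(=O)c1ccccc1)
Why: Olefin cross-metathesis of a terminal alkene with an electron-poor vinyl sulfone, which gives the E-vinyl sulfone selectively.

Step 7
Reactants: 9 rac-1-{6-(benzyloxy)-3-methoxy-2-[(2-oxo-2H-pyran-3-yl)oxy]phenyl}-2-[4-(4,4,5,5-tetramethyl-1,3,2-dioxaborolan-2-yl)phenyl]ethan-1-ol; 12 rac-(E)-1-[4-(benzyloxy)-3-hydroxyphenyl]-4-(phenylsulfonyl)but-3-en-1-ol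
Product: 13 3-{3-(benzyloxy)-2-[2-(4-{2-(benzyloxy)-5-[(E)-1-hydroxy-4-(phenylsulfonyl)but-3-en-1-yl]phenoxy}phenyl)-1-hydroxyethyl]-6-methoxyphenoxy}-2H-pyran-2-one (diastereomer mixture)
Conditions: Cu(OAc)2 (0.5 equiv), pyridine, 4 Å MS, CH2Cl2, O2 (1 atm), rt
Reagents that add atoms: none
Why: Chan–Lam oxidative C–O coupling at room temperature, mild enough for the pyrone and the vinyl sulfone; the phenol is arylated far faster than the two secondary alcohols.

Step 8
Reactants: 13 3-{3-(benzyloxy)-2-[2-(4-{2-(benzyloxy)-5-[(E)-1-hydroxy-4-(phenylsulfonyl)but-3-en-1-yl]phenoxy}phenyl)-1-hydroxyethyl]-6-methoxyphenoxy}-2H-pyran-2-one (diastereomer mixture)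
Product: 16 macrocyclic diol bis(benzyl ether), via Diels–Alder lactone 14 (not isolated), via sulfonyl cyclohexadiene 15 (not isolated)
Conditions: 1,2-dichlorobenzene (1 mM, slow addition), 2,6-lutidine (3 equiv), BHT (cat.), 160 °C
Reagents that add atoms: none
Why: Proposed new method: intramolecular normal-demand Diels–Alder of the electron-rich 3-aryloxy-2-pyrone with the vinyl sulfone, in which the nucleophilic pyrone C6 bonds to the electrophilic sulfone β-carbon and C3 to the α-carbon (so the alkyl arm ends up meta to the ether oxygen), followed by retro-[4+2] loss of CO2 and β-elimination of benzenesulfinic acid, creates benzene ring B and closes the 18-membered ring at once; the closest known reaction type is the intramolecular pyrone/vinyl sulfone Diels–Alder–decarboxylation–desulfination used to build cyclophane arenes, here extended to a non-hydroxylated pyrone ether and a β-alkyl vinyl sulfone.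

Step 9
Reactants: 16 macrocyclic diol bis(benzyl ether)
Product: 17 target CNP0179896.0
Conditions: H2 (4 atm), 10 % Pd/C, EtOAc–AcOH, cat. HCl, 40 °C
Reagents that add atoms: none
Why: Heterogeneous hydrogenolysis cleaves both benzyl ethers and, acid-assisted, both electron-rich benzylic C–OH bonds, which erases the two racemic carbinol centres and gives the achiral target.

**Compound list**
1 | 3-fluoro-4-methoxyphenol | COc1ccc(O)cc1F | starting material
2 | 4-(benzyloxy)-2-fluoro-1-methoxybenzene | COc1ccc(OCc2ccccc2)cc1F | intermediate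
3 | aryllithium: [6-(benzyloxy)-2-fluoro-3-methoxyphenyl]lithium | [Li]c1c(F)c(OC)ccc1OCc1ccccc1 | intermediate (not isolated)
4 | 6-(benzyloxy)-2-fluoro-3-methoxybenzaldehyde | O=Cc1c(F)c(OC)ccc1OCc1ccccc1 | intermediate
5 | 3-hydroxy-2H-pyran-2-one | O=C1OC=CC=C1O | starting material
6 | 6-(benzyloxy)-3-methoxy-2-[(2-oxo-2H-pyran-3-yl)oxy]benzaldehyde | O=Cc1c(OC2=CC=COC2=O)c(OC)ccc1OCc1ccccc1 | intermediate
7 | 2-[4-(bromomethyl)phenyl]-4,4,5,5-tetramethyl-1,3,2-dioxaborolane | BrCc1ccc(cc1)B1OC(C)(C)C(C)(C)O1 | starting material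
8 | benzylzinc bromide: {[4-(4,4,5,5-tetramethyl-1,3,2-dioxaborolan-2-yl)phenyl]methyl}zinc bromide | Br[Zn]Cc1ccc(cc1)B1OC(C)(C)C(C)(C)O1 | intermediate (not isolated)
9 | rac-1-{6-(benzyloxy)-3-methoxy-2-[(2-oxo-2H-pyran-3-yl)oxy]phenyl}-2-[4-(4,4,5,5-tetramethyl-1,3,2-dioxaborolan-2-yl)phenyl]ethan-1-ol | COc1ccc(OCc2ccccc2)c(C(O)Cc2ccc(cc2)B2OC(C)(C)C(C)(C)O2)c1OC1=CC=COC1=O | intermediate
10 | 4-(benzyloxy)-3-hydroxybenzaldehyde | O=Cc1ccc(OCc2ccccc2)c(O)c1 | starting material
11 | rac-1-[4-(benzyloxy)-3-hydroxyphenyl]but-3-en-1-ol | C=CCC(O)c1ccc(OCc2ccccc2)c(O)c1 | intermediate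
12 | rac-(E)-1-[4-(benzyloxy)-3-hydroxyphenyl]-4-(phenylsulfonyl)but-3-en-1-ol | OC(C/C=C/S(=O)(=O)c1ccccc1)c1ccc(OCc2ccccc2)c(O)c1 | intermediate
13 | 3-{3-(benzyloxy)-2-[2-(4-{2-(benzyloxy)-5-[(E)-1-hydroxy-4-(phenylsulfonyl)but-3-en-1-yl]phenoxy}phenyl)-1-hydroxyethyl]-6-methoxyphenoxy}-2H-pyran-2-one (diastereomer mixture, both carbinol centres racemic) | COc1ccc(OCc2ccccc2)c(C(O)Cc2ccc(cc2)Oc2cc(ccc2OCc2ccccc2)C(O)C/C=C/S(=O)(=O)c2ccccc2)c1OC1=CC=COC1=O | intermediate
14 | Diels–Alder lactone: macrocyclic 2-oxabicyclo[2.2.2]oct-5-en-3-one with pyrone C6 bonded to the sulfone β-carbon and pyrone C3 (bridgehead, aryloxy) bonded to the sulfonyl-bearing carbon (stereoisomer mixture) | COc1ccc(OCc3ccccc3)c(C(O)Cc3ccc(cc3)Oc3cc(ccc3OCc3ccccc3)C(O)CC3C4C=CC(C(=O)O4)(O2)C3S(=O)(=O)c3ccccc3)c12 | intermediate (not isolated)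
15 | sulfonyl cyclohexadiene: macrocyclic 1-aryloxy-6-(phenylsulfonyl)cyclohexa-1,3-diene left after CO2 loss from 14 (stereoisomer mixture) | COc1ccc(OCc3ccccc3)c(C(O)Cc3ccc(cc3)Oc3cc(ccc3OCc3ccccc3)C(O)CC3C=CC=C(O2)C3S(=O)(=O)c3ccccc3)c12 | intermediate (not isolated)
16 | macrocyclic diol bis(benzyl ether): the target ring system with both phenols as benzyl ethers and an OH on the benzylic carbon attached to ring A and on the benzylic carbon attached to ring C (diastereomer mixture) | COc1ccc(OCc3ccccc3)c(C(O)Cc3ccc(cc3)Oc3cc(ccc3OCc3ccccc3)C(O)Cc3cccc(c3)O2)c12 | intermediate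
17 | target CNP0179896.0 (achiral 18-membered bis(bibenzyl) diaryl ether) | COc1ccc(O)c2c1Oc1cccc(c1)CCc1ccc(O)c(c1)Oc1ccc(cc1)CC2 | target

**Totals**
Total step count: 9.
Longest linear sequence: 7 steps (steps 1, 2, 3, 4, 7, 8, 9).

**Three steps most likely to fail**

Step 8 (macrocyclising cycloaddition). The β-alkyl vinyl sulfone is a sluggish dienophile and the ring closure has to compete with oligomerisation. Fallback: make ring B and the macrocycle in separate operations. Set out from 6 and 12 and heat them together at 0.5 M (1,2-dichlorobenzene, 2,6-lutidine, 150 °C). The same cycloaddition now runs between two molecules, through the bimolecular Diels–Alder lactone F1 and the sulfonyl cyclohexadiene aldehyde F2, to the diaryl ether aldehyde F3. Addition of benzylzinc bromide 8 (3 equiv, MgCl2, THF) to the aldehyde gives the seco boronate F4. An intramolecular Chan–Lam etherification (Cu(OAc)2, pyridine, O2, 2 mM) then closes the ring and comes back to the route at 16.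

Step 3 (SNAr with the hydroxypyrone). The pyronolate is a weak nucleophile and the pyrone ring may be opened by the base. Fallback: reverse the polarity of the C–O bond formation. Set out from 4: 2-(methylsulfonyl)ethanol and NaH in DMF give by SNAr the sulfonylethyl ether F5, which loses methyl vinyl sulfone in the same flask to give the salicylaldehyde F6. Copper-catalysed O-vinylation of this phenol with purchased 3-bromo-2H-pyran-2-one (BrC1=CC=COC1=O; CuI, N,N-dimethylglycine, Cs2CO3, dioxane, 80 °C) comes back to the route at 6.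

Step 7 (Chan–Lam coupling of a pinacol boronate). Pinacol esters couple more slowly than boronic acids and the phenol is ortho-substituted. Fallback: make the ether by Ullmann coupling of an aryl bromide and install the sulfone afterwards. Set out from 6 and 11: zinc insertion into purchased 4-bromobenzyl bromide gives the bromobenzylzinc bromide F7, which adds to 6 to give the aryl bromide carbinol F8. CuI/picolinic acid/K3PO4 (DMSO, 80 °C) couples it with phenol 11 to the terminal alkene diaryl ether F9. Cross-metathesis with phenyl vinyl sulfone (Grubbs II, CH2Cl2, 40 °C) comes back to the route at 13.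

**Further compounds**
F1 | step 8 | bimolecular Diels–Alder lactone | O=Cc1c(OC23C=CC(OC2=O)C(CC(O)c2ccc(OCc4ccccc4)c(O)c2)C3S(=O)(=O)c2ccccc2)c(OC)ccc1OCc1ccccc1
F2 | step 8 | sulfonyl cyclohexadiene aldehyde | O=Cc1c(OC2=CC=CC(CC(O)c3ccc(OCc4ccccc4)c(O)c3)C2S(=O)(=O)c2ccccc2)c(OC)ccc1OCc1ccccc1
F3 | step 8 | diaryl ether aldehyde | O=Cc1c(Oc2cccc(CC(O)c3ccc(OCc4ccccc4)c(O)c3)c2)c(OC)ccc1OCc1ccccc1
F4 | step 8 | seco boronate | COc1ccc(OCc2ccccc2)c(C(O)Cc2ccc(cc2)B2OC(C)(C)C(C)(C)O2)c1Oc1cccc(CC(O)c2ccc(OCc3ccccc3)c(O)c2)c1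
F5 | step 3 | sulfonylethyl ether | O=Cc1c(OCCS(C)(=O)=O)c(OC)ccc1OCc1ccccc1
F6 | step 3 | salicylaldehyde | O=Cc1c(O)c(OC)ccc1OCc1ccccc1
F7 | step 7 | bromobenzylzinc bromide | Br[Zn]Cc1ccc(Br)cc1
F8 | step 7 | aryl bromide carbinol | COc1ccc(OCc2ccccc2)c(C(O)Cc2ccc(Br)cc2)c1OC1=CC=COC1=O
F9 | step 7 | terminal alkene diaryl ether | COc1ccc(OCc2ccccc2)c(C(O)Cc2ccc(cc2)Oc2cc(ccc2OCc2ccccc2)C(O)CC=C)c1OC1=CC=COC1=O
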